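## The problem

The target **21** is built from two 6,8-dimethoxy-7-oxygenated coumarins: rings A and B (unprimed locants) carry the free C7–OH, and rings C and D (primed locants) are intact isofraxidin. The two halves are joined by an ether from C3 of ring B to O7', not by a carbon–carbon bond. This ether is the central difficulty: its carbon is a vinylic position alpha to a lactone carbonyl, and its oxygen is a phenol oxygen flanked by two methoxy groups and delocalised into a lactone, so substitution at an sp2 carbon by this phenoxide is badly matched. Ring A has four contiguous oxygens in a fixed order (O1 on C8a, OMe on C8, OH on C7, OMe on C6) next to the carbon that starts ring B, and this pattern must be set without isomers. The target has no stereocentre, so any sp3 centre made on the way is transient, directs nothing and needs no control. The fragile groups are the two lactones, which open in aqueous base (reversibly while the cis-cinnamate geometry is kept), and the easily oxidised 2,6-dimethoxyphenol at C7. The enabling feature is that C3 is bonded to exactly three atoms that can arrive separately (C2, C4 and O7') and that C7–OH is para to C4a. C3 can therefore be made as the sp3 carbon of an aldehyde-derived electrophile, and ring B can be raised to the coumarin level last by loss of hydride from C4 through a para-quinone methide.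

## Retrosynthesis

**21 to 19.** The first move cuts no skeletal bond; it removes the C3=C4 double bond and leads to the racemic 3-aryloxy-3,4-dihydrocoumarin **19**. The neighbouring options keep C3 sp2: copper-mediated coupling of a 3-halocoumarin with isofraxidin **13**, or a Perkin-type condensation of a salicylaldehyde with the aryloxyacetic acid of **13**. The first asks a weak, di-ortho-substituted phenoxide to substitute at a vinylic carbon; the second needs hot anhydride and a protected C7 oxygen. With C3 sp3, the ether becomes an ordinary substitution problem. The forward step is a DDQ dehydrogenation through the para-quinone methide **20**, whose acidic C3–H lets it tautomerise to **21**. It must stop at the coumarin, which is plausible because the product phenol is conjugated with the lactone carbonyl and is less electron-rich than **19**.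

**19 to 17.** Cutting the lactone bond O1–C2 and masking both ring A phenols as methoxymethyl (MOM) ethers gives the acyclic alpha-aryloxy acid **17**. MOM is preferred to benzyl because hydrogenolysis would threaten the C3'=C4' bond of ring D. One acid treatment should remove both acetals (dihydroxy acid **18**) and close ring B through the freed C8a phenol.

**17 to 11, 12 and 13.** This is the key disconnection: C2–C3 and C3–O7' are cut together. C2 becomes chloroform **12**, O7' stays on intact isofraxidin **13**, and C3 becomes the carbonyl carbon of the arylacetaldehyde **11**. The neighbouring cut, O-alkylation of **13** with an alpha-halo-beta-arylpropanoate, needs a separately made secondary halide that can eliminate to a cinnamate. A Mitsunobu reaction on the alpha-hydroxy ester is sound but longer, and is kept as the fallback. In the three-component Jocic–Reeve coupling, trichloromethide adds to **11** to give carbinol **14**, base closes **14** to the gem-dichloroepoxide **15**, and the phenoxide of **13** attacks its unhindered CH carbon. The acyl chloride **16** that results is hydrolysed to **17**. The simplification is large: one partner is a solvent, one is a purchasable natural product used whole, and the third is a simple arene with a two-carbon chain. Three measures strengthen the step: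
- the ring A ortho oxygen is capped as a MOM ether so it cannot open the epoxide itself;
- excess chloroform is evaporated before hydroxide is added, so no dichlorocarbene meets the phenoxide;
- **13** is used in excess (recoverable) with little water, so it can compete with hydroxide.

**11 to 9.** The aldehyde carbon is traced to the internal carbon of an allyl group; the C=C bond of the allylarene **9** is cleaved oxidatively through diol **10**. The neighbouring route, methoxymethylene Wittig homologation of a salicylaldehyde, ends with acid hydrolysis of an enol ether next to two aryl MOM acetals. Loss of the ortho acetal there would send the aldehyde to a benzofuran. Buffered osmium/periodate cleavage involves no acid.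

**9 to 8, 6 and 5.** The bond C4a–C4 (aryl–CH2) is cut by an aromatic Claisen rearrangement. **9** is the MOM ether of the ortho-allylphenol **8**, which comes through dienone **7** from the allyl ether **6** of phenol **5**. In **6** one ortho carbon and the para carbon already carry methoxy groups, so the allyl group has only one place to go. The same phenol oxygen later becomes O1.

**5 to 2 and 1.** The C8a–O bond is cut back to the MOM ether **2** of 2,6-dimethoxyphenol **1**. Lithiation next to a methoxy group (aryllithium **3**), borylation (boronate **4**) and oxidation install the fourth oxygen. **2** has a mirror plane, so its two lithiation sites are equivalent and only one phenol can form. A neighbouring entry from syringaldehyde (bromination, copper-mediated hydroxylation) would give the same oxygen pattern but with a formyl group, which would need the homologation rejected above.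

## Roads not taken

**Alternative 1:** Ring A is cut across C8a–C4a and C5–C6, back to 4-(benzyloxy)-3-methoxy-2-(tert-butyldimethylsilyloxy)furan A2 and methyl propiolate A3.
- Forward key step: A2 adds to A3 across furan C2 and C5; the oxa-bridged adduct opens and aromatises to methyl 4-benzyloxy-5-hydroxy-3-methoxy-2-(tert-butyldimethylsilyloxy)benzoate A1.
- Merits: the polarity of the siloxyfuran fixes the regiochemistry. All four ring A oxygens arrive differentiated (silyl ether on C8a, OMe on C8, benzyl ether on C7, free OH on C6), with an ester marking C4a. No organolithium step is needed.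
- Weak points: it solves the arene, which is the lesser problem. After A1 the C6 hydroxyl must be methylated, the ester reduced and extended by one carbon, and ring B and the C3–O7' ether are still to be made. The benzyl ether would have to be removed by hydrogenolysis in the presence of coumarin double bonds. A2 is hydrolytically labile and takes several steps to prepare.
- Comparison: in oxygen differentiation this road is better. The chosen plan sets against it that only the two phenols need masking and both are unmasked together, that the symmetry of **2** and the single free ortho position of **6** fix the regiochemistry just as firmly, and that the ring is bought, not built.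

**Alternative 2:** Rings A and B are cut at once (C5–C6, C8–C8a, O1–C2), back to 1,3-dimethoxyacetone A5 and dimethyl 2-[(6,8-dimethoxy-2-oxochromen-7-yl)oxy]-4-(methoxymethylidene)pentanedioate A6.
- Forward key step: with KOt-Bu one alpha carbon of A5 adds to the methoxymethylidene carbon with loss of methoxide and the other attacks the adjacent ester. Ring A aromatises with free C7 and C8a hydroxyls, and the latter lactonises to the 3,4-dihydro derivative of the target, A4, which is the same compound as **19**.
- Merits: one step makes both rings, no protecting groups are needed, and the ether in A6 would come from ordinary O-alkylation of **13**. This is shorter and, for the ether, simpler than the chosen plan.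
- Weak points: in A6 the aryloxy group is beta to the acidic allylic CH2, so alkoxide can expel isofraxidin by a vinylogous E1cB elimination. The ester alpha to the aryloxy group is a competing acylation site. Ring D and the product lactone are exposed to alkoxide, and the electron-rich diphenolic product is oxidation-prone in base. A double condensation of an alpha-alkoxy ketone in this crowded setting is the least precedented step of any of the plans.
- Comparison: the chosen plan sets against the shorter route that each of its ring-forming and bond-forming events is an established reaction, that its aryloxy-bearing carbon has no eliminable arrangement in **17**, and that base is aqueous hydroxide at 0 °C, not alkoxide.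

**Alternative 3:** Ring D is cut at C4'–C4a' (with O1'–C2' re-formed), back to 3-[2,6-dimethoxy-3-(prop-2-ynyloxy)phenoxy]-6,8-dimethoxy-7-(methoxymethoxy)chromen-2-one A8.
- Forward key step: heating A8 in N,N-diethylaniline near 200 °C causes propargyl Claisen rearrangement to C4a', a 1,5-hydrogen shift and a six-electron oxa-electrocyclisation, giving 3-[(6,8-dimethoxy-2H-chromen-7-yl)oxy]-6,8-dimethoxy-7-(methoxymethoxy)chromen-2-one A7.
- Merits: the step is thermal and neutral, with no competing nucleophile. Only one ortho position is free, so the regiochemistry is secure. It does not depend on purchased isofraxidin.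
- Weak points: A8 already contains the C3–O ether and the complete coumarin of rings A and B, so the hard bond is only moved into the preparation of A8. C2' of A7 is still CH2 and needs an allylic oxidation to the lactone next to electron-rich rings. Ring D is assembled atom by atom although it can be bought as part of **13**.
- Comparison: the key step here is cleaner than a base-mediated three-component coupling, and that is a real advantage. The chosen plan sets against it that its key step makes the difficult ether itself and spends no steps on rings C and D.

Key step: step 7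

Assumption: isofraxidin **13** is taken as a purchasable natural coumarin; since **21** has no stereocentre, every chiral intermediate is carried as a racemate.

## Route

Step 1
Reactants: 1 2,6-dimethoxyphenol
Product: 2 1,3-dimethoxy-2-(methoxymethoxy)benzene
Conditions: MOMCl, i-Pr2NEt, CH2Cl2, 0 °C to rt
Reagents that add atoms: chloromethyl methyl ether, COCCl
Why: O-alkylation of a phenol with an alpha-chloro ether (acetal protection); the MOM ether should survive organolithium, heat and base up to step 7 and leave with acid in step 8.

Step 2
Reactants: 2 1,3-dimethoxy-2-(methoxymethoxy)benzene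
Product: 5 2,4-dimethoxy-3-(methoxymethoxy)phenol, via aryllithium 3 (not isolated), via dimethyl arylboronate 4 (not isolated)
Conditions: n-BuLi, TMEDA, THF, 0 °C; B(OMe)3, −78 °C to rt; then H2O2 (30% aq), AcOH, 0 °C to rt
Reagents that add atoms: hydrogen peroxide, OO (the phenol oxygen); n-butyllithium, [Li]CCCC and trimethyl borate, COB(OC)OC (atoms held only in 3 and 4)
Why: Directed ortho-metalation next to a methoxy group (the two possible sites of 2 are equivalent by symmetry), borylation and oxidative 1,2-shift of the aryl group from boron to oxygen, the standard passage from a 1,2,3-trialkoxybenzene to a 2,3,4-trialkoxyphenol; the acidic peroxide medium spares the electron-rich phenol from autoxidation in base.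

Step 3
Reactants: 5 2,4-dimethoxy-3-(methoxymethoxy)phenol
Product: 6 1,3-dimethoxy-2-(methoxymethoxy)-4-(prop-2-enyloxy)benzene
Conditions: allyl bromide, K2CO3, acetone, reflux
Reagents that add atoms: allyl bromide, C=CCBr
Why: Williamson ether synthesis; the phenoxide is alkylated on oxygen by a primary allylic bromide.

Step 4
Reactants: 6 1,3-dimethoxy-2-(methoxymethoxy)-4-(prop-2-enyloxy)benzene
Product: 8 2,4-dimethoxy-3-(methoxymethoxy)-6-(prop-2-enyl)phenol, via ortho-dienone 7 (not isolated)
Conditions: N,N-diethylaniline, 190 °C
Reagents that add atoms: none
Why: Aromatic Claisen rearrangement ([3,3]-sigmatropic shift) followed by tautomerisation of dienone 7; one ortho carbon and the para carbon carry methoxy groups, so the allyl group should end on the single free ortho carbon, and the MOM acetal is inert to neutral heat.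

Step 5
Reactants: 8 2,4-dimethoxy-3-(methoxymethoxy)-6-(prop-2-enyl)phenol
Product: 9 1,3-dimethoxy-2,4-bis(methoxymethoxy)-5-(prop-2-enyl)benzene
Conditions: MOMCl, i-Pr2NEt, CH2Cl2, 0 °C to reflux
Reagents that add atoms: chloromethyl methyl ether, COCCl
Why: Acetal protection of the new phenol as in step 1; this oxygen is the future O1 and must stay masked through the key step so that it cannot open the epoxide.

Step 6
Reactants: 9 1,3-dimethoxy-2,4-bis(methoxymethoxy)-5-(prop-2-enyl)benzene
Product: 11 2-[3,5-dimethoxy-2,4-bis(methoxymethoxy)phenyl]acetaldehyde, via diol 10 (not isolated)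
Conditions: OsO4 (cat.), NaIO4, 2,6-lutidine, dioxane–H2O, rt
Reagents that add atoms: osmium tetroxide, O=[Os](=O)(=O)=O (delivers the oxygens of diol 10, one of which remains as the aldehyde oxygen; regenerated by sodium periodate, [Na+].[O-]I(=O)(=O)=O)
Why: Lemieux–Johnson oxidation: catalytic dihydroxylation of the terminal alkene and periodate cleavage of diol 10; the lutidine buffer keeps the medium non-acidic for the MOM ethers, and the enolisable aldehyde is used crude at once.

Step 7
Reactants: 11 2-[3,5-dimethoxy-2,4-bis(methoxymethoxy)phenyl]acetaldehyde; 12 chloroform; 13 isofraxidin (7-hydroxy-6,8-dimethoxychromen-2-one)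
Product: 17 2-[(6,8-dimethoxy-2-oxochromen-7-yl)oxy]-3-[3,5-dimethoxy-2,4-bis(methoxymethoxy)phenyl]propanoic acid (racemic), via trichloromethyl carbinol 14 (not isolated), via gem-dichloroepoxide 15 (not isolated), via acyl chloride 16 (not isolated)
Conditions: 12 as solvent, DBU, −10 °C to rt; concentrate; then 13 (excess), NaOH, DME–H2O, 0 °C to rt; then 1 M HCl
Reagents that add atoms: sodium hydroxide, [Na+].[OH-] (the hydroxyl oxygen of the carboxyl group)
Why: DBU generates trichloromethide from chloroform, which adds to the aldehyde carbon of 11 (C2–C3) to give carbinol 14; after the excess chloroform is removed, NaOH closes 14 by 3-exo-tet displacement of chloride to the gem-dichloroepoxide 15, the phenoxide of 13 opens 15 by SN2 attack at its CH carbon (C3–O7'), the alpha-chloro alkoxide collapses to acyl chloride 16, and hydroxide then acid convert 16 into 17. The closest known reaction type is the Jocic–Reeve (Bargellini-type) conversion of trichloromethyl carbinols and phenoxides into alpha-aryloxy acids, run here in the same flask as the amidine-promoted addition of chloroform to an aldehyde. No ring of the product closes; the only ring formed is the transient oxirane of 15. The new stereocentre C3 has no controlling element and forms racemic, which is acceptable because it becomes sp2 in step 9. Opening at C3 and not at the dichlorinated carbon follows from the shielding and poor SN2 reactivity of a carbon that bears two chlorines and an oxygen. Opening by the ring A ortho oxygen is excluded by its MOM ether, and alkylation through O1' is disfavoured because the 7-oxido group makes the lactone of 13 a vinylogous carboxylate that resists hydroxide at 0 °C, while any lactone opened after etherification should reclose on acidification. Aldol condensation of 11 is held down by running the first stage dilute in chloroform at low temperature, and competition from hydroxide in the second stage by an excess of 13 and a minimum of water. Removing the chloroform before NaOH is added keeps dichlorocarbene away from the phenoxide.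

Step 8
Reactants: 17 2-[(6,8-dimethoxy-2-oxochromen-7-yl)oxy]-3-[3,5-dimethoxy-2,4-bis(methoxymethoxy)phenyl]propanoic acid (racemic)
Product: 19 3-[(6,8-dimethoxy-2-oxochromen-7-yl)oxy]-7-hydroxy-6,8-dimethoxy-3,4-dihydrochromen-2-one (racemic), via dihydroxy acid 18 (not isolated)
Conditions: 3 M HCl, THF, 50 °C; then p-TsOH·H2O (cat.), toluene, reflux (Dean–Stark)
Reagents that add atoms: none
Why: Acid hydrolysis of both aryl MOM acetals gives 18, whose C8a phenol then closes ring B by acid-catalysed 6-exo-trig acyl substitution at the carboxyl group with azeotropic removal of water (dihydrocoumarin formation from a 3-(2-hydroxyaryl)propanoic acid); the coumarin of rings C and D and the alkyl aryl ether are stable to acid.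

Step 9
Reactants: 19 3-[(6,8-dimethoxy-2-oxochromen-7-yl)oxy]-7-hydroxy-6,8-dimethoxy-3,4-dihydrochromen-2-one (racemic)
Product: 21 3-[(6,8-dimethoxy-2-oxochromen-7-yl)oxy]-7-hydroxy-6,8-dimethoxychromen-2-one, via para-quinone methide 20 (not isolated)
Conditions: DDQ, 1,4-dioxane, 80 °C
Reagents that add atoms: none
Why: DDQ dehydrogenation of a 3,4-dihydrocoumarin: hydride abstraction from benzylic C4, assisted by the para C7–OH, gives quinone methide 20, which tautomerises through its acidic C3–H (alpha to the lactone carbonyl) to the aromatic coumarin; the product phenol is conjugated with the lactone and less oxidisable than 19, so the reaction should stop there, and the racemic centre at C3 disappears.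

## Compound list

1 | 2,6-dimethoxyphenol | COc1cccc(OC)c1O | starting material
2 | 1,3-dimethoxy-2-(methoxymethoxy)benzene | COCOc1c(OC)cccc1OC | intermediate
3 | [2,4-dimethoxy-3-(methoxymethoxy)phenyl]lithium | [Li]c1ccc(OC)c(OCOC)c1OC | intermediate (not isolated)
4 | dimethyl [2,4-dimethoxy-3-(methoxymethoxy)phenyl]boronate | COB(OC)c1ccc(OC)c(OCOC)c1OC | intermediate (not isolated)
5 | 2,4-dimethoxy-3-(methoxymethoxy)phenol | Oc1ccc(OC)c(OCOC)c1OC | intermediate
6 | 1,3-dimethoxy-2-(methoxymethoxy)-4-(prop-2-enyloxy)benzene | C=CCOc1ccc(OC)c(OCOC)c1OC | intermediate
7 | 2,4-dimethoxy-3-(methoxymethoxy)-6-(prop-2-enyl)cyclohexa-2,4-dien-1-one (racemic) | O=C1C(CC=C)C=C(OC)C(OCOC)=C1OC | intermediate (not isolated)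
8 | 2,4-dimethoxy-3-(methoxymethoxy)-6-(prop-2-enyl)phenol | Oc1c(CC=C)cc(OC)c(OCOC)c1OC | intermediate
9 | 1,3-dimethoxy-2,4-bis(methoxymethoxy)-5-(prop-2-enyl)benzene | C=CCc1cc(OC)c(OCOC)c(OC)c1OCOC | intermediate
10 | 3-[3,5-dimethoxy-2,4-bis(methoxymethoxy)phenyl]propane-1,2-diol (racemic) | OCC(O)Cc1cc(OC)c(OCOC)c(OC)c1OCOC | intermediate (not isolated)
11 | 2-[3,5-dimethoxy-2,4-bis(methoxymethoxy)phenyl]acetaldehyde | O=CCc1cc(OC)c(OCOC)c(OC)c1OCOC | intermediate
12 | chloroform | ClC(Cl)Cl | starting material
13 | isofraxidin (7-hydroxy-6,8-dimethoxychromen-2-one) | COc1cc2ccc(=O)oc2c(OC)c1O | starting material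
14 | 1,1,1-trichloro-3-[3,5-dimethoxy-2,4-bis(methoxymethoxy)phenyl]propan-2-ol (racemic) | OC(Cc1cc(OC)c(OCOC)c(OC)c1OCOC)C(Cl)(Cl)Cl | intermediate (not isolated)
15 | 2,2-dichloro-3-{[3,5-dimethoxy-2,4-bis(methoxymethoxy)phenyl]methyl}oxirane (racemic) | ClC1(Cl)OC1Cc1cc(OC)c(OCOC)c(OC)c1OCOC | intermediate (not isolated)
16 | 2-[(6,8-dimethoxy-2-oxochromen-7-yl)oxy]-3-[3,5-dimethoxy-2,4-bis(methoxymethoxy)phenyl]propanoyl chloride (racemic) | ClC(=O)C(Cc1cc(OC)c(OCOC)c(OC)c1OCOC)Oc1c(OC)cc2ccc(=O)oc2c1OC | intermediate (not isolated)
17 | 2-[(6,8-dimethoxy-2-oxochromen-7-yl)oxy]-3-[3,5-dimethoxy-2,4-bis(methoxymethoxy)phenyl]propanoic acid (racemic) | OC(=O)C(Cc1cc(OC)c(OCOC)c(OC)c1OCOC)Oc1c(OC)cc2ccc(=O)oc2c1OC | intermediate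
18 | 3-(2,4-dihydroxy-3,5-dimethoxyphenyl)-2-[(6,8-dimethoxy-2-oxochromen-7-yl)oxy]propanoic acid (racemic) | OC(=O)C(Cc1cc(OC)c(O)c(OC)c1O)Oc1c(OC)cc2ccc(=O)oc2c1OC | intermediate (not isolated)
19 | 3-[(6,8-dimethoxy-2-oxochromen-7-yl)oxy]-7-hydroxy-6,8-dimethoxy-3,4-dihydrochromen-2-one (racemic) | COc1cc2CC(Oc3c(OC)cc4ccc(=O)oc4c3OC)C(=O)Oc2c(OC)c1O | intermediate
20 | 3-[(6,8-dimethoxy-2-oxochromen-7-yl)oxy]-6,8-dimethoxy-3H-chromene-2,7-dione (racemic) | O=C1C(OC)=CC(=CC(Oc3c(OC)cc4ccc(=O)oc4c3OC)C(=O)O2)C2=C1OC | intermediate (not isolated)
21 | 3-[(6,8-dimethoxy-2-oxochromen-7-yl)oxy]-7-hydroxy-6,8-dimethoxychromen-2-one | COc1cc2cc(Oc3c(OC)cc4ccc(=O)oc4c3OC)c(=O)oc2c(OC)c1O | target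

## Step count and risk

Total step count: 9. Longest linear sequence: 9 steps (1 to 21); 12 and 13 enter at step 7.

**Step 7 (key step).**
- What may go wrong: base-induced self-aldol condensation of the arylacetaldehyde before trichloromethide is captured; interception of epoxide 15 by hydroxide or chloride faster than by the delocalised, di-ortho-substituted phenoxide; opening of ring D of 13 so that alkylation occurs through O1'.
- Fallback: it sets out from 11 and returns at 17. Decarboxylative trichloromethylation of 11 (Cl3CCO2Na, Cl3CCO2H, DMF, rt) needs no amine base and gives 14, which is now isolated. NaOH in DME–H2O alone takes 14 through 15 to 3-[3,5-dimethoxy-2,4-bis(methoxymethoxy)phenyl]-2-hydroxypropanoic acid F1. MeI and K2CO3 in DMF give methyl 3-[3,5-dimethoxy-2,4-bis(methoxymethoxy)phenyl]-2-hydroxypropanoate F2. A Mitsunobu reaction of F2 with 13 (PPh3, DIAD, THF) forms the C3–O7' bond by SN2 displacement under neutral conditions, where no hydroxide competes and the acidity of 13 is an asset, giving methyl 2-[(6,8-dimethoxy-2-oxochromen-7-yl)oxy]-3-[3,5-dimethoxy-2,4-bis(methoxymethoxy)phenyl]propanoate F3. LiOH in THF–H2O followed by HCl gives 17, with ring D reclosing on acidification.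

**Step 9.**
- What may go wrong: over-oxidation of the electron-rich ring A phenol, or capture of the quinone methide at C4 by water or by the reduced quinone before it tautomerises.
- Fallback: it sets out from 19 and returns at 21. Acetylation (Ac2O, pyridine) gives 3-[(6,8-dimethoxy-2-oxochromen-7-yl)oxy]-6,8-dimethoxy-2-oxo-3,4-dihydrochromen-7-yl acetate F4. Radical bromination at the benzylic C4 (NBS, AIBN cat., PhCF3, 80 °C) gives 4-bromo-3-[(6,8-dimethoxy-2-oxochromen-7-yl)oxy]-6,8-dimethoxy-2-oxo-3,4-dihydrochromen-7-yl acetate F5. Et3N removes HBr across C3–C4 to give 3-[(6,8-dimethoxy-2-oxochromen-7-yl)oxy]-6,8-dimethoxy-2-oxochromen-7-yl acetate F6. Brief methanolysis (K2CO3, MeOH, 0 °C) frees the phenol of 21.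

**Step 6.**
- What may go wrong: loss of the arylacetaldehyde by over-oxidation to the arylacetic acid, or by enolisation and aldol condensation during the aqueous oxidative work-up.
- Fallback: it sets out from 5 and returns at 11, making the aldehyde by a final anhydrous alcohol oxidation. MOMCl and i-Pr2NEt convert 5 into 1,3-dimethoxy-2,4-bis(methoxymethoxy)benzene F7. n-BuLi in THF at 0 °C lithiates ortho to the stronger MOM-oxy director to give [3,5-dimethoxy-2,4-bis(methoxymethoxy)phenyl]lithium F8. Ethylene oxide then gives 2-[3,5-dimethoxy-2,4-bis(methoxymethoxy)phenyl]ethanol F9. Dess–Martin periodinane buffered with NaHCO3 in CH2Cl2 gives 11.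

**Step 8.**
- What may go wrong: re-attack of the released formaldehyde on the electron-rich rings (hydroxymethylation or methylene bridging), and incomplete ring closure because lactonisation is an equilibrium in wet acid.
- Fallback: it sets out from 17 and returns at 19. ZnBr2 and n-PrSH in CH2Cl2 cleave both acetals under anhydrous conditions and trap the methoxymethyl unit on sulfur, giving 18, which is isolated. Carbodiimide lactonisation (EDC·HCl, CH2Cl2) then closes ring B irreversibly. No compound outside the compound list is made (F0).

**Step 2.**
- What may go wrong: incomplete or unselective metalation, or attack of n-BuLi on the crowded alkoxy-bearing carbons with displacement of an alkoxy group.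
- Fallback: it sets out from 2 and returns at 5. NBS in MeCN brominates para to a methoxy group, the same carbon, to give 1-bromo-2,4-dimethoxy-3-(methoxymethoxy)benzene F10. Bromine–lithium exchange (n-BuLi, THF, −78 °C) gives 3 unambiguously, and 3 is carried through 4 to 5 as in step 2.

## Further compounds

F1 | step 7 | 3-[3,5-dimethoxy-2,4-bis(methoxymethoxy)phenyl]-2-hydroxypropanoic acid (racemic) | OC(=O)C(O)Cc1cc(OC)c(OCOC)c(OC)c1OCOC
F2 | step 7 | methyl 3-[3,5-dimethoxy-2,4-bis(methoxymethoxy)phenyl]-2-hydroxypropanoate (racemic) | COC(=O)C(O)Cc1cc(OC)c(OCOC)c(OC)c1OCOC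
F3 | step 7 | methyl 2-[(6,8-dimethoxy-2-oxochromen-7-yl)oxy]-3-[3,5-dimethoxy-2,4-bis(methoxymethoxy)phenyl]propanoate (racemic) | COC(=O)C(Cc1cc(OC)c(OCOC)c(OC)c1OCOC)Oc1c(OC)cc2ccc(=O)oc2c1OC
F4 | step 9 | 3-[(6,8-dimethoxy-2-oxochromen-7-yl)oxy]-6,8-dimethoxy-2-oxo-3,4-dihydrochromen-7-yl acetate (racemic) | COc1cc2CC(Oc3c(OC)cc4ccc(=O)oc4c3OC)C(=O)Oc2c(OC)c1OC(C)=O
F5 | step 9 | 4-bromo-3-[(6,8-dimethoxy-2-oxochromen-7-yl)oxy]-6,8-dimethoxy-2-oxo-3,4-dihydrochromen-7-yl acetate (racemic, mixture of diastereomers) | COc1cc2C(Br)C(Oc3c(OC)cc4ccc(=O)oc4c3OC)C(=O)Oc2c(OC)c1OC(C)=O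
F6 | step 9 | 3-[(6,8-dimethoxy-2-oxochromen-7-yl)oxy]-6,8-dimethoxy-2-oxochromen-7-yl acetate | COc1cc2cc(Oc3c(OC)cc4ccc(=O)oc4c3OC)c(=O)oc2c(OC)c1OC(C)=O
F7 | step 6 | 1,3-dimethoxy-2,4-bis(methoxymethoxy)benzene | COCOc1ccc(OC)c(OCOC)c1OC
F8 | step 6 | [3,5-dimethoxy-2,4-bis(methoxymethoxy)phenyl]lithium | [Li]c1cc(OC)c(OCOC)c(OC)c1OCOC
F9 | step 6 | 2-[3,5-dimethoxy-2,4-bis(methoxymethoxy)phenyl]ethanol | OCCc1cc(OC)c(OCOC)c(OC)c1OCOC
F0 | step 8 | none | none
F10 | step 2 | 1-bromo-2,4-dimethoxy-3-(methoxymethoxy)benzene | Brc1ccc(OC)c(OCOC)c1OC
A1 | alternative 1 | methyl 4-benzyloxy-5-hydroxy-3-methoxy-2-(tert-butyldimethylsilyloxy)benzoate | COC(=O)c1cc(O)c(OCc2ccccc2)c(OC)c1O[Si](C)(C)C(C)(C)C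
A2 | alternative 1 | 4-(benzyloxy)-3-methoxy-2-(tert-butyldimethylsilyloxy)furan | CC(C)(C)[Si](C)(C)Oc1occ(OCc2ccccc2)c1OC
A3 | alternative 1 | methyl propiolate | C#CC(=O)OC
A4 | alternative 2 | 3-[(6,8-dimethoxy-2-oxochromen-7-yl)oxy]-7-hydroxy-6,8-dimethoxy-3,4-dihydrochromen-2-one (racemic) | COc1cc2CC(Oc3c(OC)cc4ccc(=O)oc4c3OC)C(=O)Oc2c(OC)c1O
A5 | alternative 2 | 1,3-dimethoxyacetone | COCC(=O)COC
A6 | alternative 2 | dimethyl 2-[(6,8-dimethoxy-2-oxochromen-7-yl)oxy]-4-(methoxymethylidene)pentanedioate (racemic, alkene geometry not specified) | COC=C(CC(Oc1c(OC)cc2ccc(=O)oc2c1OC)C(=O)OC)C(=O)OC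
A7 | alternative 3 | 3-[(6,8-dimethoxy-2H-chromen-7-yl)oxy]-6,8-dimethoxy-7-(methoxymethoxy)chromen-2-one | COCOc1c(OC)cc2cc(Oc3c(OC)cc4C=CCOc4c3OC)c(=O)oc2c1OC
A8 | alternative 3 | 3-[2,6-dimethoxy-3-(prop-2-ynyloxy)phenoxy]-6,8-dimethoxy-7-(methoxymethoxy)chromen-2-one | COCOc1c(OC)cc2cc(Oc3c(OC)ccc(OCC#C)c3OC)c(=O)oc2c1OC
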